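**Retrosynthetic overview**
- Target ⇒ 3-ethoxy-1,2-dioxolane + silyl ketene acetal of methyl acetate: the C2–C3 bond is made last through the ring peroxycarbenium ion, which sets C3.
- 3-Ethoxydioxolane ⇒ peroxide-bearing enol ether: acid closes the O–C3 bond, so the 1,2-dioxolane is the only ring built and it is formed in the second-to-last step.
- Key step: enol ether ⇒ α-peroxy aldehyde + Ph3P=C(OEt)CH3, an acetyl anion equivalent. C3–C4 is made between two carbonyl-type carbons and the aldehyde oxygen leaves as Ph3P=O.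
- α-Peroxy aldehyde ⇒ (R)-2,2-disubstituted epoxide by perhydrolysis with inversion (sets C5); epoxide ⇒ methyl ketone by catalytic asymmetric CH2 transfer.
- Methyl ketone ⇒ (E)-pent-3-en-2-one + 6-phenylhexyl Grignard by Cu-catalysed asymmetric conjugate addition (sets C7). Ring order: oxirane (made, then opened), then the 1,2-dioxolane.

Assumption: the target is (3R,5S) in the ring with a (2R) side chain, as drawn; in steps 1 and 2 the ligand hand named is the one expected by analogy with published model substrates and is swapped for its mirror image if a first run shows the opposite sense.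

**Step 1**
Reactants: 1 (6-bromohexyl)benzene; 2 (E)-pent-3-en-2-one
Product: 4 (R)-4-methyl-10-phenyldecan-2-one, via 6-phenylhexylmagnesium bromide 3 (not isolated)
Conditions: Mg, Et2O, rt; then 2, CuBr·SMe2 (5 mol %), (S)-1-[(R)-2-(diphenylphosphino)ferrocenyl]ethyldicyclohexylphosphine (Josiphos, 6 mol %), t-BuOMe, −75 °C; aq NH4Cl
Reagents that add atoms: none
Why: Copper-catalysed asymmetric conjugate addition of a Grignard reagent to a linear enone (Feringa type), in which the Cu–Josiphos complex delivers the 6-phenylhexyl group 1,4 to one face of the enone and so sets the side-chain methine (C7 of the skeleton) as R, with about 90% ee expected.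

**Step 2**
Reactants: 4 (R)-4-methyl-10-phenyldecan-2-one
Product: 5 (2R)-2-methyl-2-[(2R)-2-methyl-8-phenyloctyl]oxirane
Conditions: Me3S(O)I, NaH, THF, rt; then 4, LaLi3[(R)-binaphthoxide]3 (5 mol %), tris(2,4,6-trimethoxyphenyl)phosphine oxide (5 mol %), 5 Å MS, THF, rt
Reagents that add atoms: trimethylsulfoxonium iodide, C[S+](C)(C)=O.[I-]
Why: Catalytic asymmetric Corey–Chaykovsky epoxidation (Shibasaki La–Li–binaphthoxide system, 91–97% ee reported for methyl ketones), in which the bimetallic catalyst binds ketone and ylide and transfers CH2 to one carbonyl face under catalyst control, so the quaternary oxirane carbon is formed R and the remote methine is untouched.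

**Step 3**
Reactants: 5 (2R)-2-methyl-2-[(2R)-2-methyl-8-phenyloctyl]oxirane
Product: 6 (2S,4R)-2-hydroperoxy-2,4-dimethyl-10-phenyldecan-1-ol
Conditions: anhydrous H2O2 in Et2O (8 equiv), H3PMo12O40 (2 mol %), 0 °C → rt
Reagents that add atoms: hydrogen peroxide, OO
Why: Molybdate-catalysed perhydrolysis of an epoxide (Wu-type ring opening), in which H2O2 attacks the activated oxirane at the tertiary carbon from the side opposite the leaving oxygen, so the future ring carbon C5 is formed S by inversion and the released oxygen stays on the primary carbon as a handle.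

**Step 4**
Reactants: 6 (2S,4R)-2-hydroperoxy-2,4-dimethyl-10-phenyldecan-1-ol
Product: 7 (2S,4R)-2-[(2-methoxypropan-2-yl)peroxy]-2,4-dimethyl-10-phenyldecan-1-ol
Conditions: 2-methoxypropene (1.2 equiv), pyridinium p-toluenesulfonate (2 mol %), CH2Cl2, −20 °C, 30 min; Et3N quench
Reagents that add atoms: 2-methoxypropene, COC(C)=C
Why: Chemoselective peroxyketalisation (Dussault's 2-methoxyprop-2-yl protection), in which the hydroperoxide, far more nucleophilic than the neopentyl-type primary alcohol, adds first to the protonated enol ether at low temperature, so no stereocentre is touched and short contact keeps the cyclic 1,2,4-trioxane from forming.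

**Step 5**
Reactants: 7 (2S,4R)-2-[(2-methoxypropan-2-yl)peroxy]-2,4-dimethyl-10-phenyldecan-1-ol
Product: 8 (2S,4R)-2-[(2-methoxypropan-2-yl)peroxy]-2,4-dimethyl-10-phenyldecanal
Conditions: Dess–Martin periodinane (1.3 equiv), pyridine, CH2Cl2, 0 °C → rt
Reagents that add atoms: none
Why: Buffered Dess–Martin oxidation gives the aldehyde without touching the peroxyketal, and because the alpha carbon is quaternary the alpha-peroxy aldehyde can neither enolise nor fragment in the Kornblum–DeLaMare sense, so C5 is safe.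

**Step 6**
Reactants: 9 ethoxyethene (ethyl vinyl ether)
Product: 10 (1-ethoxyethyl)triphenylphosphonium bromide (racemic)
Conditions: Ph3P·HBr (1.0 equiv), CH2Cl2, 0 °C → rt; precipitation with Et2O
Reagents that add atoms: triphenylphosphine hydrobromide, [Br-].c1ccc(cc1)[PH+](c1ccccc1)c1ccccc1
Why: Markovnikov addition of a phosphine hydrobromide to an enol ether, in which protonation gives an oxocarbenium ion that PPh3 captures (the same reaction that converts dihydropyran into its 2-phosphonium salt), and the new centre is racemic and is destroyed in the next step.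

**Step 7**
Reactants: 8 (2S,4R)-2-[(2-methoxypropan-2-yl)peroxy]-2,4-dimethyl-10-phenyldecanal; 10 (1-ethoxyethyl)triphenylphosphonium bromide
Product: 12 (4S,6R)-2-ethoxy-4-[(2-methoxypropan-2-yl)peroxy]-4,6-dimethyl-12-phenyldodec-2-ene (E/Z mixture), via phosphorus ylide 11 (not isolated)
Conditions: 10 (1.5 equiv), KN(SiMe3)2 (1.45 equiv), THF, −78 → −40 °C; then 8, −78 → 0 °C
Reagents that add atoms: none
Why: Wittig olefination with an alpha-alkoxy ylide used as an acetyl anion equivalent, in which the ylide carbon that becomes the ketone-level carbon C3 attacks the non-enolisable aldehyde carbon, so two carbonyl-type carbons are joined, and loss of Ph3P=O removes the aldehyde oxygen and turns that carbon into the future ring CH2 (C4) without touching C5, alkene geometry being irrelevant; Wittig-type olefinations of alpha-peroxy aldehydes are known with stabilised reagents, and the use of this more basic ylide next to a peroxide is the bold part of the route.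

**Step 8**
Reactants: 12 (4S,6R)-2-ethoxy-4-[(2-methoxypropan-2-yl)peroxy]-4,6-dimethyl-12-phenyldodec-2-ene
Product: 14 (5S)-3-ethoxy-3,5-dimethyl-5-[(2R)-2-methyl-8-phenyloctyl]-1,2-dioxolane (C3 epimers), via hydroperoxy enol ether 13 (not isolated)
Conditions: pyridinium p-toluenesulfonate (10 mol %), EtOH, 0 °C; then TsOH·H2O (5 mol %), rt
Reagents that add atoms: none
Why: Acid-catalysed enol ether protonation followed by intramolecular peroxyketalisation, in which C-protonation gives an oxocarbenium ion at C3, ethanol takes off the 2-methoxyprop-2-yl group and the freed hydroperoxide closes the five-membered peroxyketal, so the 1,2-dioxolane ring forms with C5 untouched and the new ketal centre (a mixture) is erased in the last step.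

**Step 9**
Reactants: 14 (5S)-3-ethoxy-3,5-dimethyl-5-[(2R)-2-methyl-8-phenyloctyl]-1,2-dioxolane; 15 tert-butyl[(1-methoxyethenyl)oxy]dimethylsilane
Product: 17 methyl 2-[(3R,5S)-3,5-dimethyl-5-[(2R)-2-methyl-8-phenyloctyl]-1,2-dioxolan-3-yl]acetate (target), via dioxolan-3-ylium ion 16 (not isolated)
Conditions: TiCl4 (1.1 equiv), 15 (2 equiv), CH2Cl2, −78 °C; H2O; SiO2 chromatography to remove the C3 epimer
Reagents that add atoms: none
Why: Lewis acid-mediated alkylation of a peroxycarbenium ion with a silyl ketene acetal (Dussault type, a Mukaiyama-like addition), in which TiCl4 ionises the ethoxy group to the planar dioxolan-3-ylium ion and the nucleophile adds mainly anti to the larger C5 substituent (the 2-methyl-8-phenyloctyl arm), giving the 3R (trans) isomer with modest selectivity, the minor C3 epimer being separated.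

**Compound list**
1 | (6-bromohexyl)benzene | BrCCCCCCc1ccccc1 | starting material
2 | (E)-pent-3-en-2-one | C/C=C/C(C)=O | starting material
3 | 6-phenylhexylmagnesium bromide | Br[Mg]CCCCCCc1ccccc1 | intermediate
4 | (R)-4-methyl-10-phenyldecan-2-one | CC(=O)C[C@H](C)CCCCCCc1ccccc1 | intermediate
5 | (2R)-2-methyl-2-[(2R)-2-methyl-8-phenyloctyl]oxirane | C[C@@]1(C[C@H](C)CCCCCCc2ccccc2)CO1 | intermediate
6 | (2S,4R)-2-hydroperoxy-2,4-dimethyl-10-phenyldecan-1-ol | OC[C@](C)(C[C@H](C)CCCCCCc1ccccc1)OO | intermediate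
7 | (2S,4R)-2-[(2-methoxypropan-2-yl)peroxy]-2,4-dimethyl-10-phenyldecan-1-ol | OC[C@](C)(C[C@H](C)CCCCCCc1ccccc1)OOC(C)(C)OC | intermediate
8 | (2S,4R)-2-[(2-methoxypropan-2-yl)peroxy]-2,4-dimethyl-10-phenyldecanal | O=C[C@](C)(C[C@H](C)CCCCCCc1ccccc1)OOC(C)(C)OC | intermediate
9 | ethoxyethene | C=COCC | starting material
10 | (1-ethoxyethyl)triphenylphosphonium bromide | CCOC(C)[P+](c1ccccc1)(c1ccccc1)c1ccccc1.[Br-] | intermediate
11 | (1-ethoxyethylidene)triphenylphosphorane | CCOC(C)=P(c1ccccc1)(c1ccccc1)c1ccccc1 | intermediate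
12 | (4S,6R)-2-ethoxy-4-[(2-methoxypropan-2-yl)peroxy]-4,6-dimethyl-12-phenyldodec-2-ene | CCOC(C)=C[C@](C)(C[C@H](C)CCCCCCc1ccccc1)OOC(C)(C)OC | intermediate
13 | (4S,6R)-2-ethoxy-4-hydroperoxy-4,6-dimethyl-12-phenyldodec-2-ene | CCOC(C)=C[C@](C)(C[C@H](C)CCCCCCc1ccccc1)OO | intermediate
14 | (5S)-3-ethoxy-3,5-dimethyl-5-[(2R)-2-methyl-8-phenyloctyl]-1,2-dioxolane | CCOC1(C)C[C@](C)(C[C@H](C)CCCCCCc2ccccc2)OO1 | intermediate
15 | tert-butyl[(1-methoxyethenyl)oxy]dimethylsilane | C=C(OC)O[Si](C)(C)C(C)(C)C | starting material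
16 | (5S)-3,5-dimethyl-5-[(2R)-2-methyl-8-phenyloctyl]-1,2-dioxolan-3-ylium | C[C+]1C[C@](C)(C[C@H](C)CCCCCCc2ccccc2)OO1 | intermediate
17 | methyl 2-[(3R,5S)-3,5-dimethyl-5-[(2R)-2-methyl-8-phenyloctyl]-1,2-dioxolan-3-yl]acetate | COC(=O)C[C@@]1(C)C[C@](C)(C[C@H](C)CCCCCCc2ccccc2)OO1 | target

**Totals**
Total step count: 9 (eight on the main line plus the one-step preparation of phosphonium salt 10).
Longest linear sequence: 8 steps (1, 2, 3, 4, 5, 7, 8, 9).

**Three steps most likely to fail**

Step 3 (epoxide perhydrolysis). The risks are partial ionisation at the tertiary carbon, which would erode C5, and acid-induced rearrangement of the epoxide to an aldehyde. The fallback sets out from 5 and comes back at 14; it keeps the acyl anion logic but moves the inverting perhydrolysis to an oxetane, where it is established. 2-Methyl-1,3-dithiane is lithiated (n-BuLi, THF, −25 °C) to 2-lithio-2-methyl-1,3-dithiane F1, which opens 5 at its CH2 carbon (DMPU, −25 °C → rt) to give (2R,4R)-2,4-dimethyl-1-(2-methyl-1,3-dithian-2-yl)-10-phenyldecan-2-ol F2 with the C5–O bond intact. PhI(OCOCF3)2 in aqueous MeCN releases (4R,6R)-4-hydroxy-4,6-dimethyl-12-phenyldodecan-2-one F3, and NaBH4 gives (4R,6R)-4,6-dimethyl-12-phenyldodecane-2,4-diol F4 as carbinol epimers. n-BuLi and TsCl sulfonylate only the secondary hydroxyl to (4R,6R)-4-hydroxy-4,6-dimethyl-12-phenyldodecan-2-yl 4-methylbenzenesulfonate F5, which KOt-Bu closes to (2R)-2,4-dimethyl-2-[(2R)-2-methyl-8-phenyloctyl]oxetane F6. Ethereal H2O2 with catalytic Me3SiOTf (−78 → 0 °C) opens the oxetane at the tertiary carbon with inversion to (4S,6R)-4-hydroperoxy-4,6-dimethyl-12-phenyldodecan-2-ol F7. 2-Methoxypropene and pyridinium p-toluenesulfonate give (4S,6R)-4-[(2-methoxypropan-2-yl)peroxy]-4,6-dimethyl-12-phenyldodecan-2-ol F8, and Dess–Martin oxidation gives (4S,6R)-4-[(2-methoxypropan-2-yl)peroxy]-4,6-dimethyl-12-phenyldodecan-2-one F9. TsOH in EtOH removes the peroxyketal, the hydroperoxy ketone closes to (5S)-3,5-dimethyl-5-[(2R)-2-methyl-8-phenyloctyl]-1,2-dioxolan-3-ol F10, and this is ketalised in the same flask to 14.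

Step 7 (alpha-alkoxy ylide on the alpha-peroxy aldehyde). The aldehyde is neopentyl-like, and the strongly basic ylide may decompose or attack the O–O bond before it olefinates. The fallback sets out from 8 and comes back at 12 through a two-stage Horner–Wittig sequence with a less basic, more nucleophilic phosphine oxide anion. Ph2PCl and 1,1-diethoxyethane give (1-ethoxyethyl)diphenylphosphine oxide F11. LiN(i-Pr)2 at −78 °C gives (1-ethoxy-1-lithioethyl)diphenylphosphine oxide F12, which adds to 8 at −78 °C to give (4S,6R)-2-(diphenylphosphoryl)-2-ethoxy-4-[(2-methoxypropan-2-yl)peroxy]-4,6-dimethyl-12-phenyldodecan-3-ol F13. This adduct can be purified, and KH in THF then brings about syn-elimination of diphenylphosphinate to give 12.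

Step 9 (C3 selectivity and survival of the peroxide under TiCl4). The face selectivity is modest and the ketene acetal adduct may be hard to separate from its epimer. The fallback sets out from 14 and comes back at 17, installing the side chain as an allyl group and trimming it oxidatively. TiCl4 and allyltrimethylsilane at −78 °C give (3S,5S)-3,5-dimethyl-5-[(2R)-2-methyl-8-phenyloctyl]-3-(prop-2-en-1-yl)-1,2-dioxolane F14 through ion 16, and the epimers are separated at this stage. Ozone (CH2Cl2/MeOH, −78 °C, then Me2S) gives 2-[(3R,5S)-3,5-dimethyl-5-[(2R)-2-methyl-8-phenyloctyl]-1,2-dioxolan-3-yl]acetaldehyde F15. NaClO2/NaH2PO4/2-methyl-2-butene gives 2-[(3R,5S)-3,5-dimethyl-5-[(2R)-2-methyl-8-phenyloctyl]-1,2-dioxolan-3-yl]acetic acid F16, and Me3SiCHN2 in MeOH/toluene gives 17.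

**Further compounds**
F1 | step 3 | 2-lithio-2-methyl-1,3-dithiane | [Li]C1(C)SCCCS1
F2 | step 3 | (2R,4R)-2,4-dimethyl-1-(2-methyl-1,3-dithian-2-yl)-10-phenyldecan-2-ol | CC1(C[C@@](C)(C[C@H](C)CCCCCCc2ccccc2)O)SCCCS1
F3 | step 3 | (4R,6R)-4-hydroxy-4,6-dimethyl-12-phenyldodecan-2-one | CC(=O)C[C@@](C)(C[C@H](C)CCCCCCc1ccccc1)O
F4 | step 3 | (4R,6R)-4,6-dimethyl-12-phenyldodecane-2,4-diol | CC(O)C[C@@](C)(C[C@H](C)CCCCCCc1ccccc1)O
F5 | step 3 | (4R,6R)-4-hydroxy-4,6-dimethyl-12-phenyldodecan-2-yl 4-methylbenzenesulfonate | CC(C[C@@](C)(C[C@H](C)CCCCCCc1ccccc1)O)OS(=O)(=O)c1ccc(C)cc1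
F6 | step 3 | (2R)-2,4-dimethyl-2-[(2R)-2-methyl-8-phenyloctyl]oxetane | CC1C[C@@](C)(C[C@H](C)CCCCCCc2ccccc2)O1
F7 | step 3 | (4S,6R)-4-hydroperoxy-4,6-dimethyl-12-phenyldodecan-2-ol | CC(O)C[C@](C)(C[C@H](C)CCCCCCc1ccccc1)OO
F8 | step 3 | (4S,6R)-4-[(2-methoxypropan-2-yl)peroxy]-4,6-dimethyl-12-phenyldodecan-2-ol | CC(O)C[C@](C)(C[C@H](C)CCCCCCc1ccccc1)OOC(C)(C)OC
F9 | step 3 | (4S,6R)-4-[(2-methoxypropan-2-yl)peroxy]-4,6-dimethyl-12-phenyldodecan-2-one | CC(=O)C[C@](C)(C[C@H](C)CCCCCCc1ccccc1)OOC(C)(C)OC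
F10 | step 3 | (5S)-3,5-dimethyl-5-[(2R)-2-methyl-8-phenyloctyl]-1,2-dioxolan-3-ol | CC1(O)C[C@](C)(C[C@H](C)CCCCCCc2ccccc2)OO1
F11 | step 7 | (1-ethoxyethyl)diphenylphosphine oxide | CCOC(C)P(=O)(c1ccccc1)c1ccccc1
F12 | step 7 | (1-ethoxy-1-lithioethyl)diphenylphosphine oxide | [Li]C(C)(OCC)P(=O)(c1ccccc1)c1ccccc1
F13 | step 7 | (4S,6R)-2-(diphenylphosphoryl)-2-ethoxy-4-[(2-methoxypropan-2-yl)peroxy]-4,6-dimethyl-12-phenyldodecan-3-ol | CCOC(C)(C(O)[C@](C)(C[C@H](C)CCCCCCc1ccccc1)OOC(C)(C)OC)P(=O)(c1ccccc1)c1ccccc1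
F14 | step 9 | (3S,5S)-3,5-dimethyl-5-[(2R)-2-methyl-8-phenyloctyl]-3-(prop-2-en-1-yl)-1,2-dioxolane | C=CC[C@@]1(C)C[C@](C)(C[C@H](C)CCCCCCc2ccccc2)OO1
F15 | step 9 | 2-[(3R,5S)-3,5-dimethyl-5-[(2R)-2-methyl-8-phenyloctyl]-1,2-dioxolan-3-yl]acetaldehyde | O=CC[C@@]1(C)C[C@](C)(C[C@H](C)CCCCCCc2ccccc2)OO1
F16 | step 9 | 2-[(3R,5S)-3,5-dimethyl-5-[(2R)-2-methyl-8-phenyloctyl]-1,2-dioxolan-3-yl]acetic acid | OC(=O)C[C@@]1(C)C[C@](C)(C[C@H](C)CCCCCCc2ccccc2)OO1
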